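Read the race between the two first steps off the earliest readings, then fence the answer in from both sides.

| setting | amber | green | summer | noon | dawn | spring | midnight |
|---|---|---|---|---|---|---|---|
| substrate | 0.69 M | 0.34 M | 0.69 M | 0.69 M | 0.69 M | 0.69 M | 0.69 M |
| coupling partner | 1.8 M | 2.76 M | 2.76 M | 2.76 M | 2.76 M | 2.76 M | 2.76 M |
| rival reagent | 0.552 M | 0.552 M | 0.552 M | 0.150 M | 1.20 M | 0.200 M | 0.800 M |
| remark | run made earlier | run made earlier |  |  |  |  |  |
| time |  |  | 3.0 min | 3.0 min | 3.0 min | 3.0 min | 3.0 min |

- amber (time / s: target / %, side product A / %, side product B / %): 10.0: 5.9, 19.5, 1.0; 20.0: 11.1, 32.3, 1.0; 30.0: 14.1, 38.3, 3.5; 40.0: 17.1, 43.2, 3.8; 50.0: 19.4, 48.2, 5.5; 60.0: 19.3, 49.5, 5.6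
- green (time / s: target / %, side product A / %, side product B / %): 10.0: 10.0, 20.3, 1.6; 12.0: 12.5, 24.8, 0.6; 20.0: 17.3, 34.0, 1.3; 30.0: 21.2, 42.6, 1.5; 50.0: 27.7, 51.6, 2.6; 60.0: 28.8, 54.5, 2.6

(readings scatter by 0.5 percentage points)

- a species is counted by the substrate in it: one side product B counts as two
- candidate steps: substrate + rival reagent -> side product A; substrate + target -> side product B; substrate + coupling partner <-> target

- all flasks from highest to lowest share of target in all that became target or side product A or side product B, at 3.0 min (summer / noon / dawn / spring / midnight)
- the same order at 40 s (summer / noon / dawn / spring / midnight)
- the share of target in all that became target or side product A or side product B of the flask you put first, at 3.0 min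
- the share of target in all that became target or side product A or side product B of the flask you put last, at 3.0 min

At 10.0 s amber has lost about 2.26% of its coupling partner but already 24.4% of its rival reagent, and green 12.5% of its rival reagent, so target over side product A, multiplied by the charged c(rival reagent)/c(coupling partner), gives a rough comparison of the two pulls on the substrate, and the charged rival reagent overstates what acted. Amber gives 0.0928 and green 0.0985. We carry their mean, a selectivity factor, 0.0957. The five flasks share one c(coupling partner), so the opening ratio of side product A to target, c(rival reagent)/(factor × c(coupling partner)), climbs with the rival charge. We therefore rank them by rising rival charge at both times. For noon that ratio is 0.568. For dawn the opening share of target is 18.0%, our estimate for last place.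

Noon has little rival reagent to spend, so we fence it. Target is also eaten: half of amber's last side product B is target lost, which is 12.7% of the target made. The share is then target left over target left, plus side product A, plus twice the target lost.

From above, we allow noon no side product A and amber's loss, which gives 77.5%. From below, we let the loss grow with target over coupling partner, granting noon target at its opening share of the charge, so the loss is 27.3%. Holding the rival at its charge then gives 39.5%. Side product A cannot pass the rival charge, 21.7% of the substrate, so counting the whole charge as reacted tightens this to 44.7%.

The forecast gives noon > spring > summer > midnight > dawn at 3.0 min, noon > spring > summer > midnight > dawn at 40 s, 52% and 18%, with “The order stays the same at both times”; its top lies inside our fence.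

The flasks give noon > spring > summer > midnight > dawn and noon > spring > summer > midnight > dawn, with noon at 48.8% and dawn at 17.0%.

    substrate + rival reagent → side product A (k = 0.0490 M⁻¹ s⁻¹)
    substrate + target → side product B (k = 0.0130 M⁻¹ s⁻¹)
    substrate + coupling partner ⇌ target (K = 3.50 M⁻¹, k = 0.00470 M⁻¹ s⁻¹)

Noon stands inside the fence, above its lower edge. In noon, part of that margin is the falling level of rival reagent, which acts together with the time given, against ten times as long: held at its charge, noon gives 41.1%, beside our held reckoning of 39.5%, and at 30.0 min noon's share is 20.7%.

On the neighbour of dawn with 1.1 M of coupling partner, the factor gives an opening share of 8.06%. That flask gives 7.98%.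

The data come from a simulation on assumed constants, noise included.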